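Early in the red run, the one run made so far, you see substrate fall to 0.3 % by 0.500 d while target stands at 13.4 %, so the target arrives late, out of forms you are not shown.

common to all: substrate 0.10 M
- red: capture agent 0.20 M; temperature 90 °C; run made earlier
- delta: capture agent 0.100 M; temperature 90 °C; time 25 d
- gamma: capture agent 0.100 M; at 70 °C until 12 d, from then on at 110 °C; time 25 d
- zeta: capture agent 0.100 M; temperature 110 °C; time 25 d
- theta: capture agent 0.100 M; temperature 70 °C; time 25 d

red run (percent of the substrate charged)

| time / d | target / % | substrate / % |
|---|---|---|
| 0.208 | 2.7 | 7.5 |
| 0.333 | 6.8 | 2.6 |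
| 0.500 | 13.4 | 0.3 |
| 0.833 | 25.9 | 0.2 |
| 1.67 | 47.1 | 0 |
| 2.50 | 54.9 | 0.2 |

(scatter of a reading: 0.3 percentage points)

- a species is counted by the substrate in it: one idle adduct or side product counts as two
- amounts and yields of target count idle adduct too
- the numbers in the tables scatter with a standard deviation of 0.3 percentage points
- on the list of suspects stand: intermediate B -> intermediate C; substrate + intermediate E -> side product; intermediate D -> target; substrate -> intermediate C; intermediate C <-> intermediate E; capture agent + intermediate A -> trapped intermediate; substrate + target <-> idle adduct; intermediate A -> intermediate D; intermediate C -> intermediate D; substrate <-> intermediate A; intermediate A <-> intermediate B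
- in an amount of target, one idle adduct counts as one target
- the earlier runs do not show what temperature does; that part of a forecast is a guess
- no earlier run changes the charge of capture agent; that part of a forecast is a guess

1. the flask that comes out highest in amount of target, in percent of the substrate charged, or "all alike" when all lie within 1.5 percentage points (delta / gamma / zeta / theta / all alike)
2. target at the end, in percent of the substrate charged, delta
3. target at the end, in percent of the substrate charged, gamma
4. target at the end, in percent of the substrate charged, zeta
5. target at the end, in percent of the substrate charged, theta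

Turn the question round: what would have to be true for the flasks to read alike? Start from the red run's end. Its target readings at 0.833 d, 1.67 d and 2.50 d are equally spaced, and each step is 0.368 of the one before. Summing the shrinking steps gives a plateau near 59.4 %. I assume the remainder was caught by capture agent, so the loss per target goes with the charge of capture agent. Dividing by the red charge gives 3.41 /M: call this the odds per molar, substrate lost per target per molar of capture agent, a selectivity factor. At delta's charge the odds are 0.341, so I commit to 74.6 % target in delta.

Now work in powers of ten. Near that yield, a change of 1.5 percentage points means a shift in the common logarithm of the odds of 0.0350. Halving the charge of capture agent, by comparison, shifts it 0.301. So reading alike needs heat, from 70 °C to 110 °C, to leave capture and its rival steps matched inside that narrow window. The runs show nothing of temperature, so my guess is that the flasks part, with heat lowering the odds: zeta highest, and gamma, cold until 12 d, beside theta.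

The forecast also says zeta, but it sets delta lower than I do, at 70 %, with gamma 66 %, zeta 73 % and theta 66 %, holding that “Flasks therefore differ only in selectivity”. The flasks give delta 69.8 %, gamma 47.3 %, zeta 89.2 % and theta 43.7 %, so zeta is highest.

    intermediate B → intermediate C (k = 4.70 × 10⁻⁶ /s, Ea = 127 kJ/mol)
    substrate + intermediate E → side product (k = 2.30 × 10⁻⁴ /M/s, Ea = 63.0 kJ/mol)
    intermediate D → target (k = 2.10 × 10⁻⁶ /s, Ea = 121 kJ/mol)
    substrate → intermediate C (k = 5.90 × 10⁻⁶ /s, Ea = 129 kJ/mol)
    intermediate C ⇌ intermediate E (K = 0.280, k = 1.70 × 10⁻⁶ /s, Ea = 111 kJ/mol, ΔH = −34.0 kJ/mol)
    capture agent + intermediate A → trapped intermediate (k = 2.00 × 10⁻⁴ /M/s, Ea = 65.0 kJ/mol)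
    substrate + target ⇌ idle adduct, settled at all times (K = 3.10 /M, ΔH = 6.00 kJ/mol)
    intermediate A → intermediate D (k = 3.00 × 10⁻⁶ /s, Ea = 107 kJ/mol)
    intermediate C → intermediate D (k = 2.40 × 10⁻⁶ /s, Ea = 126 kJ/mol)
    substrate ⇌ intermediate A (K = 3.10, k = 1.80 × 10⁻⁵ /s, Ea = 115 kJ/mol, ΔH = −49.0 kJ/mol)
    intermediate A ⇌ intermediate B (K = 31.0, k = 2.30 × 10⁻⁶ /s, Ea = 110 kJ/mol, ΔH = −35.0 kJ/mol)
    (constants at 70 °C)

Delta's odds at the end are 0.413, against the 0.341 you reckoned. Theta and zeta stand 1.01 apart in the logarithm of the odds, outside the window. The largest single effect in the difference of 46 points between zeta and theta is what temperature does to the path from substrate to intermediate C: without it the difference is 18 points. Gamma's end odds are 3.15 times what the odds per molar give at its charge, and with that factor held, 0.040 M of capture agent gives odds of 0.430. That neighbour of gamma holds 29.5 % trapped intermediate to 67.5 % target, odds of 0.437.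

Readings and results were generated by integration on assumed constants; the scatter is artificial.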